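## Structural features

The target is a single benzene ring without any stereocentre, so no stereocentres stand next to each other and nothing has to be controlled in that respect. With the ring numbered from the acetoxy carbon, C1 carries the acetate, C2 and C4 carry free hydroxyls, C3 and C5 carry hydrogen, and C6 carries an unbranched pentadecyl chain. The three oxygens form a 1,2,4-trioxygenated (hydroxyquinol) array, which makes the ring very electron-rich and prone to air oxidation to a quinone whenever a phenoxide is present. The acetate sits on the most hindered oxygen, flanked by the C2 hydroxyl and the chain, and as a catechol monoester it can migrate to O2 or be solvolysed under mildly basic or nucleophilic conditions. The carbon skeleton is simple, and the real difficulty is to tell three phenolic oxygens apart, to acylate O1 alone, and to uncover O2 and O4 without moving the acetyl group. The hydroxyls on C2 and C4 are meta to each other and both meta to the chain on C6, which is the pattern of a polyketide 5-alkylresorcinol, ring carbons C2 to C6 corresponding to carbons 3 to 7 of a 3,5,7-trioxoacyl chain whose tail is the pentadecyl group. The key step exploits this by letting ring C1 arise from the chain carbon next to the carboxyl group, which already bears an ether oxygen, so that the ring bond C1–C6 is formed with O1 protected while O2 and O4 appear as free phenols from ketones.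

## Logic of the disconnections

**16 to 15.** The two O–Si bonds at O2 and O4 are cut. The acetate must already be in place when the phenols are uncovered, and a silyl ether can be removed without base, under which a catechol monoacetate would migrate or cleave. The gain is an endgame that closes with a single deprotection. The forward step must cleave aryl silyl ethers with buffered acidic fluoride and be worked up near neutrality.

**15 to 13 (through 14).** The O1–acetyl bond is cut, then the O1–benzyl bond. Hydrogenolysis is orthogonal to the silyl ethers and exposes O1 alone, so the acylation needs no selectivity between oxygens. The gain is that the hindered oxygen is addressed by itself. The demand is that 14, which has a silyl ether on the neighbouring oxygen, is acylated before any silyl shift, and it is therefore not isolated.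

**13 to 12.** The two O–Si bonds are cut again, now in the protecting sense. Since 12 already holds the three oxygens in two classes, one ether and two phenols, a single exhaustive silylation suffices and no selective protection is needed. The demand is only that both phenols, including the one beside the benzyloxy group, are silylated completely.

**12 to 9 (through 10 and 11).** The ring bond C1–C6 is cut and a carboxyl carbon is restored on C1. This opens the arene to the acyclic chain 9, in which every ring oxygen already sits on the right carbon and in the right form. The gain is the largest of the route, because the ring and the full oxygen differentiation reduce to a linear chain. The forward step must favour aldol closure of chain C-2 onto C-7 over Claisen closure and O-cyclisation, and must lose the carboxyl group from a quaternary carbon. The methyl ester is retained as the ester least hindered towards hydroxide, and the benzyl ether because it survives hydroxide and is removed orthogonally to silyl.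

**9 to 6 + 8.** The chain bond C-6–C-7 is cut. The C15 tail and the C-7 carbonyl come from the fatty acyl donor 8, and the nucleophile is the terminal carbon of the trianion of 6. An acyl donor with an acidic C–H would quench such a polyanion, so the chain is grown from the ester end with amides that carry no acidic proton at the reacting site. The demand is a clean third deprotonation at the terminal methyl of 6 and a prompt, mildly acidic work-up.

**8 to 7.** The amide C–N bond is cut. An N-methoxy-N-methyl amide is preferred to an ester or an acid chloride because its chelated adduct does not release the acidic product while unreacted trianion is present, so the advanced fragment 6 can be used in a one-to-one ratio. The gain is a commercial acid chloride as the source of the tail. The demand is no more than a routine amide formation.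

**6 to 4 + 5.** The chain bond C-4–C-5 is cut. The same logic applies one level down: the dianion of 4 is acetylated by 5. The gain is a four-carbon keto ester that already carries the ether oxygen. The demand is selective ionisation of the methyl group after the C-2 proton.

**4 to 2 + 3.** The C-2–O bond is cut. A carbenoid O–H insertion places the benzyloxy group on the carbon between the two carbonyls and avoids the enolate chemistry of an alkoxyacetate, which is prone to self-condensation. The gain is that the ether oxygen comes from 3 itself. The demand is slow addition of 2, so that the carbenoid meets the alcohol and not a second molecule of diazo compound.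

**2 to 1.** The bond between C-2 and the diazo nitrogen is cut. Diazo transfer to the activated methylene of 1 is routine and starts the route from a bulk chemical. The demand is only a sulfonyl azide that is safe to handle.

## Other disconnections considered

Alternative 1: The cut goes through the C6–chain bond and the C1–O bond, with an aryne as the six-carbon synthon and no ring closure. In the forward direction 1,5-bis(benzyloxy)-2,3-dibromobenzene A1 would undergo bromine–lithium exchange with pentadecyllithium A3 at the bromine next to the ether, and loss of the metal halide from the resulting aryllithium would release 3,5-bis(benzyloxy)benzyne A2. A second equivalent of A3 would add to A2 at C6, the aryne carbon remote from the C2 ether. The C1 aryllithium so formed would be trapped by a borate ester and oxidised with peroxide in the same flask to 2,4-bis(benzyloxy)-6-pentadecylphenol A4. Acetylation of A4 would give 2,4-bis(benzyloxy)-6-pentadecylphenyl acetate A5, and hydrogenolysis of A5 would release 16.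
- In its favour: O1 is born as the only free phenol in A4; the regiochemistry follows the known bias of 3-alkoxyarynes such as A2; the last step is a neutral hydrogenolysis of A5 that cannot move the acetate.
- Against it: A1 needs its own multistep preparation; A3 must be made from the halide and serves as both exchange reagent and nucleophile; alkylation by the alkyl bromide formed in the exchange, self-trapping of A2 by aryllithium and benzylic metalation of the ethers are all plausible diversions.
- Comparison: on structure it differentiates the oxygens as well as the chosen plan and has the better endgame (two steps from A4 against three from 12). On mechanism its key step rests on a precedented reaction class, whereas step 6 does not, so it is the better there. On step economy it should be the equal or the better if A1 can be reached in about three steps. The chosen plan is preferable only in avoiding cryogenic organolithium chemistry with a waxy C15 reagent and in building the ring from cheap acyclic pieces.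

Alternative 2: The cut goes through the C5–C6 double bond of a ring that is not yet aromatic. The acyclic ketol 6-hydroxy-4-oxo-2-pentadecylocta-1,7-dien-3-yl acetate A6 would be closed by second-generation Grubbs catalyst RuCl2(=CHPh)(PCy3)(H2IMes), with loss of the two terminal methylene carbons as the volatile alkene, to 4-hydroxy-6-oxo-2-pentadecylcyclohex-2-en-1-yl acetate A7. Oxidation of the allylic alcohol of A7 would give 4,6-dioxo-2-pentadecylcyclohex-2-en-1-yl acetate A8, and A8 is a tautomer of 16 that should aromatise by double enolisation.
- In its favour: the acetate is placed on a saturated carbon before any phenol exists, so no oxygen differentiation and no ring protecting groups are needed; metathesis to a trisubstituted cyclohexene such as A7 is a well-established closure.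
- Against it: A6 is an α-acetoxy ketone with a β′-hydroxyl, prone to acyl shift, elimination and retro-aldol; its assembly by a crossed aldol of an α-acetoxy ketone with an enal is itself delicate; ruthenium hydrides may isomerise the allylic alcohol of A7; A8 must aromatise without losing acetic acid.
- Comparison: it is the better of the two on protecting-group economy and on the precedent of the ring-forming step, and probably somewhat shorter overall. The chosen plan has the more robust intermediates before the ring closure, and its precursor assembly uses only enolate acylations.

Alternative 3: The cut goes through the C4–C5 bond of a ring assembled from a four-carbon cyclobutenone and a two-carbon alkenyl unit. The alkenyllithium from 2-bromoheptadec-1-ene A10 would add to the ketone-like carbonyl of 3-(benzyloxy)cyclobut-3-ene-1,2-dione A9 to give 3-(benzyloxy)-4-(heptadec-1-en-2-yl)-4-hydroxycyclobut-2-en-1-one A11. Acetylation of the tertiary alkoxide of A11 would give 2-(benzyloxy)-1-(heptadec-1-en-2-yl)-4-oxocyclobut-2-en-1-yl acetate A12. In hot toluene A12 should open by four-electron electrocyclic ring opening to the dienylketene 4-(benzyloxy)-6-oxo-2-pentadecylhexa-1,3,5-trien-3-yl acetate A13. In A13 the ketene carbon (future C4) would bond to the vinyl methylene (future C5) in a six-electron electrocyclisation, and tautomerisation would give 2-(benzyloxy)-4-hydroxy-6-pentadecylphenyl acetate A14. Hydrogenolysis of A14 would give 16.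
- In its favour: the acetate is installed on the tertiary alkoxide of A11 before the arene exists; the free phenol of A14 is para to the acetate and not adjacent to it; the thermal ring expansion of 4-alkenylcyclobutenones is a well-precedented route to phenols; the final step is neutral.
- Against it: A9 and A10 both need preparation; the tertiary cyclobutenyl acetate A12 may ionise or eliminate; the ketene A13 may be intercepted before it closes; squarate-derived starting materials are costly.
- Comparison: on step economy (about five to six steps) and on the reliability of the key step it is the better of the two. On regiocontrol of the oxygens the two plans are equal. The chosen plan has cheaper feedstock and the biomimetic closure, which differentiates the oxygens during ring formation, but carries more risk in its key step.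

Key step: step 6

Remark on the chemistry (assumption): a 2-alkoxymalonate diester, the obvious three-carbon acyl donor for joining chain C-3 to C-4, has a C–H acidic enough to protonate any diketone dianion, so 9 is grown from its ester end by two Claisen-type acylations with N-methoxy-N-methyl amides; 9 is drawn as the triketo tautomer although it should exist largely as enols.

## Route

Step 1
Reactants: 1 methyl 3-oxobutanoate
Product: 2 methyl 2-diazo-3-oxobutanoate
Conditions: p-ABSA, Et3N, MeCN, 0 °C to rt
Reagents that add atoms: 4-acetamidobenzenesulfonyl azide (p-ABSA), CC(=O)Nc1ccc(cc1)S(=O)(=O)N=[N+]=[N-]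
Why: Regitz diazo transfer; the ammonium enolate of the β-keto ester attacks the terminal azide nitrogen and the triazene collapses to the diazo compound and the sulfonamide. The acceptor/acceptor diazo ester is stable enough to handle, and p-ABSA is the less hazardous sulfonyl azide.

Step 2
Reactants: 2 methyl 2-diazo-3-oxobutanoate; 3 benzyl alcohol
Product: 4 methyl 2-(benzyloxy)-3-oxobutanoate (racemic)
Conditions: Rh2(OAc)4 (1 mol %), 3 (1.5 equiv), CH2Cl2, reflux, slow addition of 2
Reagents that add atoms: none
Why: Rhodium-carbenoid O–H insertion; the carbenoid from 2 is captured by the alcohol oxygen and proton transfer in the oxonium ylide gives the α-benzyloxy β-keto ester. Slow addition suppresses carbene dimerisation, and the new stereocentre is racemic and is erased later.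

Step 3
Reactants: 4 methyl 2-(benzyloxy)-3-oxobutanoate; 5 N-methoxy-N-methylacetamide
Product: 6 methyl 2-(benzyloxy)-3,5-dioxohexanoate (racemic, enolised)
Conditions: LiN(iPr)2 (2.2 equiv), THF, −78 to 0 °C; then 5, −78 to 0 °C; cold 1 M HCl
Reagents that add atoms: none
Why: Acylation of a β-keto ester dianion (crossed Claisen condensation); the first equivalent of base removes the C-2 proton, the second the C-4 methyl proton, and the terminal carbanion adds to the N-methoxy-N-methyl amide. The chelated adduct persists until the quench, so the acidic product cannot protonate unreacted dianion.

Step 4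
Reactants: 7 hexadecanoyl chloride
Product: 8 N-methoxy-N-methylhexadecanamide
Conditions: MeNH(OMe)·HCl, Et3N (2.2 equiv), CH2Cl2, 0 °C to rt
Reagents that add atoms: N,O-dimethylhydroxylamine hydrochloride, CNOC.Cl
Why: Acyl substitution of an acid chloride by an amine (Weinreb amide formation), a routine reaction that should proceed cleanly with an unbranched fatty acid chloride.

Step 5
Reactants: 6 methyl 2-(benzyloxy)-3,5-dioxohexanoate; 8 N-methoxy-N-methylhexadecanamide
Product: 9 methyl 2-(benzyloxy)-3,5,7-trioxodocosanoate (racemic, largely enolised)
Conditions: LiN(iPr)2 (3.3 equiv), THF, −78 to 0 °C; then 8, 0 °C; cold dilute HCl to pH 3; used at once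
Reagents that add atoms: none
Why: Acylation of a diketo ester trianion (polyanion Claisen condensation); successive deprotonation at C-2, C-4 and the terminal C-6 methyl gives a trianion whose most basic, least hindered carbon attacks the amide and installs C-7 with the C15 tail. The stable tetrahedral adduct allows a one-to-one ratio, and the product is used promptly because open-chain triketo esters cyclise on storage.

Step 6
Reactants: 9 methyl 2-(benzyloxy)-3,5,7-trioxodocosanoate
Product: 12 4-(benzyloxy)-5-pentadecylbenzene-1,3-diol, via cyclic aldol adduct 10 (not isolated), via cyclohexenedione carboxylic acid 11 (not isolated)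
Conditions: 1 M KOH (degassed), H2O–THF 1:1, Ar, 0 °C to rt, then 40 °C; then 2 M HCl to pH 2, 0 °C
Reagents that add atoms: none
Why: Proposed new method: hydroxide converts 9 into its polyenolate, and the enolate carbon C-2, flanked by the ester and the C-3 ketone and carrying the benzyloxy group, should add to the C-7 ketone in a 6-(enolendo)-exo-trig aldol closure that forms the ring bond between the future C1 and C6 and gives 10. E1cB loss of the tertiary hydroxyl through the C-6 enolate and saponification of the ester should lead to 11, a β-keto acid whose decarboxylation is driven by aromatisation, and direct hydroxide attack on the ester carbonyl with expulsion of the phenoxide-like ring anion would reach the same product. The closest known reaction type is the hydroxide-mediated aldol cyclisation of 3,5,7-triketo esters and acids to resorcylates and 5-alkylresorcinols, in which the nucleophilic carbon is an unsubstituted methylene, whereas a tertiary oxygen-bearing nucleophile and aromatisation by loss of the carboxyl from a quaternary carbon have no direct model. The two stereocentres of 10 are transient and vanish on dehydration and aromatisation, so no element of stereocontrol is needed. The step needs the C-2 to C-7 aldol mode to prevail over Claisen attack of C-6 on the ester, over an aldol of the C-8 methylene onto C-3, and over O-cyclisation to a pyranone. Aqueous hydroxide favours addition to the ketone and offers neither a chelating metal nor a dehydrating acid, the α-branched ester is a poor Claisen acceptor, and C-8 is far less acidic than C-2. Because the ether oxygen rides on the nucleophilic carbon, O1 should emerge protected while O2 and O4 emerge as free phenols, and oxygen is excluded because the product is readily oxidised as its phenoxide.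

Step 7
Reactants: 12 4-(benzyloxy)-5-pentadecylbenzene-1,3-diol
Product: 13 1-(benzyloxy)-2,4-bis[(tert-butyldimethylsilyl)oxy]-6-pentadecylbenzene
Conditions: TBSCl (2.5 equiv), imidazole (5 equiv), DMF, rt
Reagents that add atoms: tert-butyldimethylsilyl chloride, CC(C)(C)[Si](C)(C)Cl
Why: Standard imidazole-mediated silylation of phenols; both hydroxyls are accessible. Silyl ethers survive hydrogenolysis and acylation and can later be removed without base.

Step 8
Reactants: 13 1-(benzyloxy)-2,4-bis[(tert-butyldimethylsilyl)oxy]-6-pentadecylbenzene
Product: 15 2,4-bis[(tert-butyldimethylsilyl)oxy]-6-pentadecylphenyl acetate, via free phenol 14 (not isolated)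
Conditions: H2 (1 atm), 10% Pd/C, EtOAc, rt; filtration through Celite under Ar; then Ac2O, pyridine, DMAP (cat.), 0 °C to rt
Reagents that add atoms: acetic anhydride, CC(=O)OC(C)=O
Why: Hydrogenolysis of the aryl benzyl ether over Pd/C leaves aryl silyl ethers intact. The oxidation- and migration-prone phenol 14 is acetylated at once by DMAP-catalysed acyl transfer in weakly basic pyridine, which keeps the phenoxide concentration low and so disfavours a silyl shift from O2 to O1.

Step 9
Reactants: 15 2,4-bis[(tert-butyldimethylsilyl)oxy]-6-pentadecylphenyl acetate
Product: 16 2,4-dihydroxy-6-pentadecylphenyl acetate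
Conditions: HF·pyridine, pyridine, THF, 0 °C to rt; pH 7 phosphate buffer work-up
Reagents that add atoms: none
Why: Fluoride-induced cleavage of aryl silyl ethers through pentacoordinate silicon under buffered acidic conditions. The medium is never basic, so the aryl acetate should neither be cleaved nor shift to the neighbouring C2 oxygen.

## Compound list

1 | methyl 3-oxobutanoate (methyl acetoacetate) | COC(=O)CC(C)=O | starting material
2 | methyl 2-diazo-3-oxobutanoate | COC(=O)C(=[N+]=[N-])C(C)=O | intermediate
3 | benzyl alcohol | OCc1ccccc1 | starting material
4 | methyl 2-(benzyloxy)-3-oxobutanoate (racemic) | COC(=O)C(OCc1ccccc1)C(C)=O | intermediate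
5 | N-methoxy-N-methylacetamide | CC(=O)N(C)OC | starting material
6 | methyl 2-(benzyloxy)-3,5-dioxohexanoate (racemic, enolised) | COC(=O)C(OCc1ccccc1)C(=O)CC(C)=O | intermediate
7 | hexadecanoyl chloride | CCCCCCCCCCCCCCCC(=O)Cl | starting material
8 | N-methoxy-N-methylhexadecanamide | CCCCCCCCCCCCCCCC(=O)N(C)OC | intermediate
9 | methyl 2-(benzyloxy)-3,5,7-trioxodocosanoate (racemic, largely enolised) | COC(=O)C(OCc1ccccc1)C(=O)CC(=O)CC(=O)CCCCCCCCCCCCCCC | intermediate
10 | methyl 1-(benzyloxy)-2-hydroxy-4,6-dioxo-2-pentadecylcyclohexane-1-carboxylate (racemic diastereomers, drawn as the neutral keto form, not isolated) | COC(=O)C1(OCc2ccccc2)C(=O)CC(=O)CC1(O)CCCCCCCCCCCCCCC | intermediate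
11 | 1-(benzyloxy)-4,6-dioxo-2-pentadecylcyclohex-2-ene-1-carboxylic acid (racemic, drawn as the neutral keto form, not isolated) | OC(=O)C1(OCc2ccccc2)C(=O)CC(=O)C=C1CCCCCCCCCCCCCCC | intermediate
12 | 4-(benzyloxy)-5-pentadecylbenzene-1,3-diol | CCCCCCCCCCCCCCCc1cc(O)cc(O)c1OCc1ccccc1 | intermediate
13 | 1-(benzyloxy)-2,4-bis[(tert-butyldimethylsilyl)oxy]-6-pentadecylbenzene | CCCCCCCCCCCCCCCc1cc(O[Si](C)(C)C(C)(C)C)cc(O[Si](C)(C)C(C)(C)C)c1OCc1ccccc1 | intermediate
14 | 2,4-bis[(tert-butyldimethylsilyl)oxy]-6-pentadecylphenol (not isolated) | CCCCCCCCCCCCCCCc1cc(O[Si](C)(C)C(C)(C)C)cc(O[Si](C)(C)C(C)(C)C)c1O | intermediate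
15 | 2,4-bis[(tert-butyldimethylsilyl)oxy]-6-pentadecylphenyl acetate | CCCCCCCCCCCCCCCc1cc(O[Si](C)(C)C(C)(C)C)cc(O[Si](C)(C)C(C)(C)C)c1OC(C)=O | intermediate
16 | 2,4-dihydroxy-6-pentadecylphenyl acetate | CCCCCCCCCCCCCCCc1cc(O)cc(O)c1OC(C)=O | target

## Step count and least certain steps

Total number of steps: 9. Longest linear sequence: 8 steps (steps 1, 2, 3, 5, 6, 7, 8 and 9); step 4 is a one-step side branch.

**Step 6 (key step, proposed new method).**
- Most likely failure: the hindered tertiary enolate adds too slowly or reversibly, so that the chain is consumed by Claisen closure, retro-Claisen fragmentation or O-cyclisation; or the quaternary ester resists cleavage and aromatisation stalls.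
- Fallback (known chemistry; sets out from 1, 5 and 8 and comes back to the route at 14): the dianion of 1 is acetylated with 5 to methyl 3,5-dioxohexanoate F1, and the trianion of F1 is acylated with 8 to methyl 3,5,7-trioxodocosanoate F2. Aqueous KOH closes F2 in the established aldol mode of 2-unsubstituted triketo esters to methyl 2,4-dihydroxy-6-pentadecylbenzoate F3. Hot aqueous KOH saponifies F3 to 2,4-dihydroxy-6-pentadecylbenzoic acid F4, which is decarboxylated by heating to 5-pentadecylbenzene-1,3-diol F5. Vilsmeier–Haack formylation (POCl3, DMF) at the ring carbon between the chain and one hydroxyl, para to the other hydroxyl, gives 2,4-dihydroxy-6-pentadecylbenzaldehyde F6. Silylation (TBSCl, imidazole) gives 2,4-bis[(tert-butyldimethylsilyl)oxy]-6-pentadecylbenzaldehyde F7. Baeyer–Villiger oxidation with mCPBA gives 2,4-bis[(tert-butyldimethylsilyl)oxy]-6-pentadecylphenyl formate F8. Mild methanolysis of the formate (NaHCO3, MeOH, 0 °C) delivers 14, which is acetylated at once as in the second half of step 8.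

**Step 5.**
- Most likely failure: incomplete third deprotonation or proton transfer between the trianion and the amide, so that acylation occurs on oxygen or not at all; and premature cyclisation of the triketo ester during work-up.
- Fallback (sets out from 6 and comes back to the route at 9): the trianion of 6 is added to hexadecanal, an aldol addition in place of the acylation, to give methyl 2-(benzyloxy)-7-hydroxy-3,5-dioxodocosanoate F9. The secondary alcohol of F9 is then oxidised with Dess–Martin periodinane (NaHCO3-buffered, short contact time) to 9.

**Step 3.**
- Most likely failure: enolisation of the acetyl donor by the dianion instead of addition, or incomplete methyl deprotonation, returning 4.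
- Fallback (sets out from 4 and comes back to the route at 6): 4 is silylated (Me3SiCl, Et3N) to methyl 2-(benzyloxy)-3-[(trimethylsilyl)oxy]but-2-enoate F10. This is deprotonated and silylated again (LiN(iPr)2, Me3SiCl, −78 °C) to 2-(benzyloxy)-1-methoxy-1,3-bis[(trimethylsilyl)oxy]buta-1,3-diene F11. In a Mukaiyama-type acylation, F11 reacts at its terminal carbon with acetyl chloride (CH2Cl2, −78 °C to rt) to give 6 after aqueous work-up, without any strongly basic carbanion meeting the acyl donor.

**Step 8.**
- Most likely failure: shift of the silyl group from O2 to O1 in the free phenol before acylation, which would place the acetate on the wrong oxygen; or sluggish acylation of the doubly flanked phenol.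
- Fallback (sets out from 12 and comes back to the route at 16): the phenols are protected as non-migrating acetals. 12 is converted with MOMCl and iPr2NEt into 1-(benzyloxy)-2,4-bis(methoxymethoxy)-6-pentadecylbenzene F12. Hydrogenolysis (H2, Pd/C) gives 2,4-bis(methoxymethoxy)-6-pentadecylphenol F13, and acetylation (Ac2O, pyridine, DMAP) gives 2,4-bis(methoxymethoxy)-6-pentadecylphenyl acetate F14. The acetals of F14 are removed with Me3SiBr in CH2Cl2 at low temperature, followed by neutral aqueous work-up, to give 16.

## Further compounds

F1 | step 6 | methyl 3,5-dioxohexanoate | COC(=O)CC(=O)CC(C)=O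
F2 | step 6 | methyl 3,5,7-trioxodocosanoate | COC(=O)CC(=O)CC(=O)CC(=O)CCCCCCCCCCCCCCC
F3 | step 6 | methyl 2,4-dihydroxy-6-pentadecylbenzoate | CCCCCCCCCCCCCCCc1cc(O)cc(O)c1C(=O)OC
F4 | step 6 | 2,4-dihydroxy-6-pentadecylbenzoic acid | CCCCCCCCCCCCCCCc1cc(O)cc(O)c1C(=O)O
F5 | step 6 | 5-pentadecylbenzene-1,3-diol | CCCCCCCCCCCCCCCc1cc(O)cc(O)c1
F6 | step 6 | 2,4-dihydroxy-6-pentadecylbenzaldehyde | CCCCCCCCCCCCCCCc1cc(O)cc(O)c1C=O
F7 | step 6 | 2,4-bis[(tert-butyldimethylsilyl)oxy]-6-pentadecylbenzaldehyde | CCCCCCCCCCCCCCCc1cc(O[Si](C)(C)C(C)(C)C)cc(O[Si](C)(C)C(C)(C)C)c1C=O
F8 | step 6 | 2,4-bis[(tert-butyldimethylsilyl)oxy]-6-pentadecylphenyl formate | CCCCCCCCCCCCCCCc1cc(O[Si](C)(C)C(C)(C)C)cc(O[Si](C)(C)C(C)(C)C)c1OC=O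
F9 | step 5 | methyl 2-(benzyloxy)-7-hydroxy-3,5-dioxodocosanoate (mixture of racemic diastereomers) | COC(=O)C(OCc1ccccc1)C(=O)CC(=O)CC(O)CCCCCCCCCCCCCCC
F10 | step 3 | methyl 2-(benzyloxy)-3-[(trimethylsilyl)oxy]but-2-enoate | COC(=O)C(OCc1ccccc1)=C(C)O[Si](C)(C)C
F11 | step 3 | 2-(benzyloxy)-1-methoxy-1,3-bis[(trimethylsilyl)oxy]buta-1,3-diene | COC(O[Si](C)(C)C)=C(OCc1ccccc1)C(=C)O[Si](C)(C)C
F12 | step 8 | 1-(benzyloxy)-2,4-bis(methoxymethoxy)-6-pentadecylbenzene | CCCCCCCCCCCCCCCc1cc(OCOC)cc(OCOC)c1OCc1ccccc1
F13 | step 8 | 2,4-bis(methoxymethoxy)-6-pentadecylphenol | CCCCCCCCCCCCCCCc1cc(OCOC)cc(OCOC)c1O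
F14 | step 8 | 2,4-bis(methoxymethoxy)-6-pentadecylphenyl acetate | CCCCCCCCCCCCCCCc1cc(OCOC)cc(OCOC)c1OC(C)=O
A1 | alternative 1 | 1,5-bis(benzyloxy)-2,3-dibromobenzene | Brc1c(Br)cc(OCc2ccccc2)cc1OCc1ccccc1
A2 | alternative 1 | 3,5-bis(benzyloxy)benzyne | C1(OCc2ccccc2)=CC(OCc2ccccc2)=CC#C1
A3 | alternative 1 | pentadecyllithium | [Li]CCCCCCCCCCCCCCC
A4 | alternative 1 | 2,4-bis(benzyloxy)-6-pentadecylphenol | CCCCCCCCCCCCCCCc1cc(OCc2ccccc2)cc(OCc2ccccc2)c1O
A5 | alternative 1 | 2,4-bis(benzyloxy)-6-pentadecylphenyl acetate | CCCCCCCCCCCCCCCc1cc(OCc2ccccc2)cc(OCc2ccccc2)c1OC(C)=O
A6 | alternative 2 | 6-hydroxy-4-oxo-2-pentadecylocta-1,7-dien-3-yl acetate (mixture of racemic diastereomers) | C=CC(O)CC(=O)C(OC(C)=O)C(=C)CCCCCCCCCCCCCCC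
A7 | alternative 2 | 4-hydroxy-6-oxo-2-pentadecylcyclohex-2-en-1-yl acetate (mixture of racemic diastereomers) | CCCCCCCCCCCCCCCC1=CC(O)CC(=O)C1OC(C)=O
A8 | alternative 2 | 4,6-dioxo-2-pentadecylcyclohex-2-en-1-yl acetate (racemic) | CCCCCCCCCCCCCCCC1=CC(=O)CC(=O)C1OC(C)=O
A9 | alternative 3 | 3-(benzyloxy)cyclobut-3-ene-1,2-dione | O=C1C=C(OCc2ccccc2)C1=O
A10 | alternative 3 | 2-bromoheptadec-1-ene | C=C(Br)CCCCCCCCCCCCCCC
A11 | alternative 3 | 3-(benzyloxy)-4-(heptadec-1-en-2-yl)-4-hydroxycyclobut-2-en-1-one (racemic) | C=C(CCCCCCCCCCCCCCC)C1(O)C(OCc2ccccc2)=CC1=O
A12 | alternative 3 | 2-(benzyloxy)-1-(heptadec-1-en-2-yl)-4-oxocyclobut-2-en-1-yl acetate (racemic) | C=C(CCCCCCCCCCCCCCC)C1(OC(C)=O)C(OCc2ccccc2)=CC1=O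
A13 | alternative 3 | 4-(benzyloxy)-6-oxo-2-pentadecylhexa-1,3,5-trien-3-yl acetate (dienylketene) | O=C=CC(OCc1ccccc1)=C(OC(C)=O)C(=C)CCCCCCCCCCCCCCC
A14 | alternative 3 | 2-(benzyloxy)-4-hydroxy-6-pentadecylphenyl acetate | CCCCCCCCCCCCCCCc1cc(O)cc(OCc2ccccc2)c1OC(C)=O
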